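I read the protic impurity as consuming its own molar amount of starting material early: 0.070 M against 1.4 M is 5.00 % of the charge, and Monday's run stands at 94.5 % by 8.00 min. The remainder, a reactive share of 95.0 %, I let fall as a first-order decay, so the logarithm of what is left falls on a straight line in time.

| flask | starting material | protic impurity | catalyst | remark | time |
|---|---|---|---|---|---|
| Monday's | 1.4 M | 0.070 M | 28 mM | run made earlier |  |
| amber | 1.4 M | 0.0700 M | 14 mM |  | 5.0 h |
| violet | 1.4 M | 0.0700 M | 14 mM |  | 15 h |

Monday's run (percent of the starting material charged)

| time / min | starting material / % | target / % | intermediate / % |
|---|---|---|---|
| 8.00 | 94.5 | 0 | 3.7 |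
| 15.0 | 92.7 | 0.9 | 2.3 |
| 25.0 | 89.6 | 1.2 | 5.1 |
| 30.0 | 90.0 | 1.0 | 6.0 |
| 40.0 | 86.2 | 0.6 | 8.3 |
| 50.0 | 86.0 | 0.5 | 8.4 |
| 60.0 | 81.3 | 1.3 | 10.3 |

(each reading ± 1 percentage point)

- what was read earlier has a scatter of 1 percentage point, one standard deviation
- no earlier run changes the charge of catalyst; that part of a forecast is a guess

- which of these there is most of at the end, counted by the starting material in it, amber (starting material / intermediate / target)
- which of these there is most of at the end, counted by the starting material in it, violet (starting material / intermediate / target)
- how much there is at the end of the one of these that leads, in percent of the starting material charged: amber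
- how much there is at the end of the one of these that leads, in percent of the starting material charged: violet

Which inputs must be known well? The reactive share enters as a fixed offset of 0.0223 of a power of ten. As for the slope, one point of scatter on Monday's fall of 14 percentage points moves it by 7.30 %. The catalyst order weighs more still: no earlier run changes that charge, and a first-order dependence at the charge of amber and violet would stretch the time scale of the decay by a factor of 2.00. That part is a guess, and I guess that the catalyst leaves this decay unchanged.

Decade time, the time in which the reactive starting material falls by one power of ten:

D = 60.0 min / log(95.0 % / 81.3 %) = 14.8 h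

log[c(starting material) / charge] = log(reactive share) − t/D

amber: t/D = 0.338, c(starting material) = 43.6 % of the charge

violet: t/D = 1.01, c(starting material) = 9.21 % of the charge

I expect starting material to lead amber. In violet I expect it not to lead, but Monday's last target reading is 1.3 % against a scatter of 1 point, so I name no leader there.

The forecast differs: starting material leads amber at 66 % and intermediate leads violet at 37 %, on the ground “Guessing first order in catalyst”.

Amber ends with starting material leading at 47.1 %, and violet with target leading at 34.5 %, its starting material at 11.6 %. Changing the catalyst charge alone from Monday's run to amber leaves the starting material at the time of Monday's last reading, scatter aside, at 82.5 %, where it stood at 82.5 %.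

    starting material → intermediate (k = 0.140 h⁻¹)
    catalyst + intermediate → catalyst + target (k = 9.50 M⁻¹ h⁻¹)
    starting material + protic impurity → quenched substrate (k = 6.70 M⁻¹ h⁻¹)
    intermediate → decomposed reagent (k = 0.150 h⁻¹)

Violet read at 40 h, where the decade time gives 0.190 %, holds 0.351 % starting material.

Readings and results are calculated for substances that don't exist; noise was put on by code.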